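**Retrosynthetic overview**

1. Labels used in the text (never in SMILES): ring A = tetrahydropyran O10–C9–C1–C2–C12–C11 (C1 carries the angelate; C9 carries C8, which bears Me, O7 and the acetyl group); ring B = γ-lactone C2–C3–O14–C13(=O)–C12; ring C = nine-membered lactone C9–C1–C2–C3–C4=C5(Me)–C6(=O)–O7–C8; ring D = a temporary γ-lactone O–C1–C9–C8–C(=O) that is not in the target.
2. Ring C is disconnected last at C4=C5 (ring-closing metathesis of an O7 methacrylate onto a C3 vinyl group); the angelate comes from acylation of C1–OH.
3. The C8 acetyl group, C8–OH and C1–OH come from ring D (Weinreb amide, then MeLi); C1, which the key step sets cis to C8, is inverted by oxidation and a 1,3-anti reduction directed by C8–OH; C12 is set by hydrogenation of C11=C12.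
4. Rings A and D form together: the unsubstituted C=C bond of 3-methyl-2-silyloxyfuran 8 adds to the 1-oxadiene O10=C11–C12=C2 of α-formylbutenolide 6 (bonds O10–C9 and C1–C2), and the silyl ketene acetal left in ring D is oxidised in the same flask to C8–OH. The enabling feature: C11, C12, C2 and the C13 lactone carbonyl of ring B are a locked, doubly activated oxadiene, and the strip O–C1–C9–C8(Me)–C(=O) of the target is a 3-methylbutenolide once the C1 oxygen is tied to the acetyl carbon (ring D), whose silyloxyfuran is nucleophilic at C1 and then electrophilic at C9.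
5. Order of ring formation: B (chiral pool, (S)-5-(hydroxymethyl)butyrolactone) → A + D (step 5) → D opened (step 6) → C (step 16).

Key step: step 5

Remark: hydroxy ketones 15 and 16 can equilibrate with a cyclic hemiketal; they are drawn and named in the open form, which is the form that is acylated. Relative configurations are given with the labels of the overview.

**Route**

Step 1
Reactants: 1 (S)-5-(hydroxymethyl)dihydrofuran-2(3H)-one
Product: 2 (S)-5-[(tert-butyldiphenylsilyloxy)methyl]dihydrofuran-2(3H)-one
Conditions: TBDPSCl, imidazole, DMF, 0 °C to rt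
Reagents that add atoms: tert-butyl(chloro)diphenylsilane, CC(C)(C)[Si](Cl)(c1ccccc1)c1ccccc1
Why: Routine silyl ether formation at the primary alcohol; the bulky group later shields one face of ring B and no stereocentre is touched.

Step 2
Reactants: 2 (S)-5-[(tert-butyldiphenylsilyloxy)methyl]dihydrofuran-2(3H)-one
Product: 3 (S)-5-[(tert-butyldiphenylsilyloxy)methyl]-3-(hydroxymethylene)dihydrofuran-2(3H)-one (enol form of the 3-formyl lactone)
Conditions: NaH, HCO2Et, Et2O (cat. EtOH), 0 °C to rt; then cold 1 M HCl
Reagents that add atoms: ethyl formate, CCOC=O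
Why: Crossed Claisen condensation of the lactone enolate with ethyl formate should stop at the stabilised sodium enolate of the β-dicarbonyl compound; C3 is not enolisable here.

Step 3
Reactants: 3 (S)-5-[(tert-butyldiphenylsilyloxy)methyl]-3-(hydroxymethylene)dihydrofuran-2(3H)-one
Product: 6 (S)-5-[(tert-butyldiphenylsilyloxy)methyl]-2-oxo-2,5-dihydrofuran-3-carbaldehyde (α-formylbutenolide; ring B), via selenide 4 (not isolated), via selenoxide 5 (not isolated)
Conditions: PhSeCl, pyridine, CH2Cl2, 0 °C; 1 M HCl wash; then 30% H2O2, CH2Cl2, 0 °C; cold NaHCO3 wash, dried solution used at once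
Reagents that add atoms: none
Why: α-Selenenylation of the β-dicarbonyl compound followed by selenoxide syn-elimination towards the only β-hydrogens (ring CH2 = C2) should give the 2-formyl enoate, as in the known preparation of 2-formyl-2-cycloalkenones; the oxidation is run without base so that the acidic γ-hydrogen at C3 is not removed.

Step 4
Reactants: 7 3-methylfuran-2(5H)-one
Product: 8 trimethyl[(3-methylfuran-2-yl)oxy]silane
Conditions: TMSOTf, Et3N, CH2Cl2, 0 °C; distilled
Reagents that add atoms: trimethylsilyl triflate, C[Si](C)(C)OS(=O)(=O)C(F)(F)F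
Why: Soft enolisation and O-silylation of the butenolide (silyl dienol ether formation) should give the aromatic 2-silyloxyfuran.

Step 5
Reactants: 6 (S)-5-[(tert-butyldiphenylsilyloxy)methyl]-2-oxo-2,5-dihydrofuran-3-carbaldehyde; 8 trimethyl[(3-methylfuran-2-yl)oxy]silane (1.3 equiv)
Product: 11 tricyclic hydroxy bis-lactone (rings A B D; C11=C12 retained; H at C9 C1 C2 all cis; C8–OH cis to H9; C3 bears CH2OTBDPS), via cycloadduct 9 (not isolated), via silyl ether 10 (not isolated)
Conditions: CH2Cl2, −78 to 0 °C (no catalyst); then DMDO (acetone), −78 °C; then aq. citric acid, THF, 0 °C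
Reagents that add atoms: dimethyldioxirane, CC1(C)OO1
Why: The unsubstituted C=C bond of 8 adds across the electron-poor 1-oxadiene O10=C11–C12=C2 of 6 in an inverse-electron-demand oxa-Diels–Alder reaction that is strongly asynchronous (vinylogous Mukaiyama–Michael bond C1–C2 first, then collapse of the enolate oxygen O10 onto C9 of the 2-silyloxyfuranium ion), which leaves silyl ketene acetal 9 intact for Rubottom oxidation by DMDO (epoxidation, silyl shift to 10, desilylation on work-up). The closest known reaction types are the hetero-Diels–Alder reactions of 2-formyl enones and alkylidene-1,3-dicarbonyl compounds with enol ethers and the domino vinylogous Mukaiyama–Michael/oxa-Michael annulations of 2-silyloxyfurans with ortho-quinone methides. Ring A closes as the six-membered ring of the [4+2] process (6-exo-trig oxa-Michael addition in the stepwise picture), and ring D is carried in by the furan and can only be cis-fused to ring A. C2 is set by attack on the face of planar ring B opposite to the CH2OTBDPS group at C3; C1 and C9 are set cis to each other by suprafacial addition to the ring alkene and cis to C3 by the endo transition state (furan ring under the oxadiene, favoured by secondary overlap and Coulomb attraction); C8 is set by attack of DMDO on the convex face of the cis-fused A/D bicycle, which puts the new OH cis to H9. Regioselectivity (C1, not C9, bonds to C2) is secured by the silyl ketene acetal, which makes the furan carbon next to the ring oxygen the nucleophilic terminus and its neighbour the electrophilic one after the first bond. Chemoselectivity for hetero- over carbo-Diels–Alder addition is secured because the latter would join the fully substituted C12 to the fully substituted silyloxy carbon, addition to the aldehyde is avoided by omitting any Lewis acid, and DMDO prefers the electron-rich ketene acetal over the push–pull enol ether C11=C12.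

Step 6
Reactants: 11 tricyclic hydroxy bis-lactone
Product: 12 Weinreb amide diol (ring D opened; C8 bears Me OH and C(=O)N(OMe)Me; C1–OH cis to the C9 side chain)
Conditions: MeNH(OMe), AlMe3, CH2Cl2, 0 °C to rt; aq. potassium sodium tartrate; used without delay
Reagents that add atoms: N,O-dimethylhydroxylamine, CNOC
Why: Weinreb aminolysis of a lactone with an aluminium amide should open ring D only, because the ring B carbonyl is a vinylogous carbonate deactivated by O10 through C11=C12; C1 keeps its configuration.

Step 7
Reactants: 12 Weinreb amide diol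
Product: 13 C1 ketone (C8–OH and Weinreb amide unchanged)
Conditions: Dess–Martin periodinane, CH2Cl2, 0 °C (no base); crude product used directly
Reagents that add atoms: none
Why: Dess–Martin oxidation of the only secondary alcohol under base-free conditions, chosen so that the β-acyloxy ketone does not lose the ring B carboxylate by elimination.

Step 8
Reactants: 13 C1 ketone
Product: 14 1,3-anti diol (C1–OH now trans to the C9 side chain)
Conditions: Me4NBH(OAc)3, MeCN/AcOH (1:1), −30 °C
Reagents that add atoms: none
Why: Evans–Saksena hydroxyl-directed reduction: the tertiary C8–OH exchanges an acetate on boron and should deliver hydride through a six-membered chair transition state to the face of the C1 ketone on which the C9 side chain lies, giving the 1,3-anti diol, i.e. C1–OH trans to C8 as in the target.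

Step 9
Reactants: 14 1,3-anti diol
Product: 15 methyl ketone diol (C8 acetyl; C1–OH and C8–OH free; C11=C12 retained)
Conditions: MeLi (4 equiv), THF, −78 to −40 °C; sat. NH4Cl
Reagents that add atoms: methyllithium, [Li]C
Why: Weinreb ketone synthesis; the chelated tetrahedral intermediate stops at the ketone stage and the deactivated ring B lactone should survive at low temperature.

Step 10
Reactants: 15 methyl ketone diol
Product: 16 saturated diol (rings A and B cis-fused; C12–H cis to C2–H)
Conditions: H2 (4 atm), palladium on carbon (Pd/C, 10%), EtOAc, rt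
Reagents that add atoms: none
Why: Heterogeneous hydrogenation of the enol ether double bond; syn addition should take place on the face of ring A opposite to C3 of ring B and to the C9 side chain, giving C12–H cis to C2–H (the cis-fused lactone, also the thermodynamic epimer at this enolisable centre).

Step 11
Reactants: 16 saturated diol; 17 angelic acid ((Z)-2-methylbut-2-enoic acid)
Product: 19 C1 angelate (C8–OH free), via mixed anhydride 18 (not isolated)
Conditions: 17, 2,4,6-trichlorobenzoyl chloride, Et3N, toluene, rt; then 16, toluene, 80 °C (no DMAP)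
Reagents that add atoms: none
Why: Yamaguchi esterification through the mixed anhydride without DMAP, conditions known to keep the (Z)-geometry of angelates; the secondary C1–OH reacts with retention and the tertiary C8–OH does not.

Step 12
Reactants: 19 C1 angelate
Product: 20 C1 angelate C8 methacrylate
Conditions: methacrylic anhydride, Sc(OTf)3 (cat.), MeCN, −20 °C
Reagents that add atoms: methacrylic anhydride, CC(=C)C(=O)OC(=O)C(C)=C
Why: Sc(OTf)3-catalysed acylation of a hindered tertiary alcohol with an anhydride; low temperature and the absence of base should avoid α-ketol rearrangement and angelate isomerisation.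

Step 13
Reactants: 20 C1 angelate C8 methacrylate
Product: 21 primary alcohol (C3–CH2OH)
Conditions: HF·pyridine, THF/pyridine, 0 °C to rt
Reagents that add atoms: none
Why: Fluoride-mediated cleavage of the silyl ether; esters and lactones are stable to buffered HF·pyridine.

Step 14
Reactants: 21 primary alcohol
Product: 22 aldehyde (C3–CHO)
Conditions: Dess–Martin periodinane, NaHCO3, CH2Cl2, 0 °C; used crude
Reagents that add atoms: none
Why: Dess–Martin oxidation of the primary alcohol under buffered conditions that should not epimerise C3.

Step 15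
Reactants: 22 aldehyde
Product: 23 diene (C3–CH=CH2 and O7 methacrylate)
Conditions: Ph3PCH3Br, KN(SiMe3)2, THF, −78 °C
Reagents that add atoms: methyltriphenylphosphonium bromide, C[P+](c1ccccc1)(c1ccccc1)c1ccccc1.[Br-]
Why: Wittig methylenation; the non-stabilised ylide should react with the aldehyde at −78 °C much faster than with the hindered methyl ketone or the esters, and the low temperature protects C3.

Step 16
Reactants: 23 diene
Product: 24 CNP0342803.2 (target)
Conditions: second-generation Hoveyda–Grubbs catalyst (10 mol%), toluene (1 mM), 80 °C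
Reagents that add atoms: none
Why: Ring-closing metathesis: the catalyst loads at the vinyl group and closes onto the methacrylate to give the trisubstituted enoate, whose (Z)-geometry is enforced by the nine-membered ring; the trisubstituted, electron-poor angelate should be inert.

**Compound list**

1 | (S)-5-(hydroxymethyl)dihydrofuran-2(3H)-one | O=C1CC[C@@H](CO)O1 | starting material
2 | (S)-5-[(tert-butyldiphenylsilyloxy)methyl]dihydrofuran-2(3H)-one | O=C1CC[C@@H](CO[Si](c2ccccc2)(c2ccccc2)C(C)(C)C)O1 | intermediate
3 | (S)-5-[(tert-butyldiphenylsilyloxy)methyl]-3-(hydroxymethylene)dihydrofuran-2(3H)-one | O=C1C(=CO)C[C@@H](CO[Si](c2ccccc2)(c2ccccc2)C(C)(C)C)O1 | intermediate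
4 | 3-formyl-3-(phenylselanyl) lactone (epimers at the selenium-bearing carbon) | O=CC1([Se]c2ccccc2)C[C@@H](CO[Si](c2ccccc2)(c2ccccc2)C(C)(C)C)OC1=O | intermediate (not isolated)
5 | selenoxide of 4 | O=CC1([Se](=O)c2ccccc2)C[C@@H](CO[Si](c2ccccc2)(c2ccccc2)C(C)(C)C)OC1=O | intermediate (not isolated)
6 | (S)-5-[(tert-butyldiphenylsilyloxy)methyl]-2-oxo-2,5-dihydrofuran-3-carbaldehyde | O=CC1=C[C@@H](CO[Si](c2ccccc2)(c2ccccc2)C(C)(C)C)OC1=O | intermediate
7 | 3-methylfuran-2(5H)-one | CC1=CCOC1=O | starting material
8 | trimethyl[(3-methylfuran-2-yl)oxy]silane | Cc1ccoc1O[Si](C)(C)C | intermediate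
9 | [4+2] cycloadduct: rings A, B and D with a silyl ketene acetal in ring D | C[Si](C)(C)OC3=C(C)[C@H]1OC=C2C(=O)O[C@H](CO[Si](c4ccccc4)(c4ccccc4)C(C)(C)C)[C@H]2[C@H]1O3 | intermediate (not isolated)
10 | C8 trimethylsilyl ether of 11 | O=C3O[C@@H]1[C@@H]2[C@@H](CO[Si](c4ccccc4)(c4ccccc4)C(C)(C)C)OC(=O)C2=CO[C@@H]1[C@@]3(C)O[Si](C)(C)C | intermediate (not isolated)
11 | tricyclic hydroxy bis-lactone (rings A, B, D) | O=C3O[C@@H]1[C@@H]2[C@@H](CO[Si](c4ccccc4)(c4ccccc4)C(C)(C)C)OC(=O)C2=CO[C@@H]1[C@@]3(C)O | intermediate
12 | Weinreb amide diol (C1–OH cis to the C9 side chain) | CON(C)C(=O)[C@](C)(O)[C@H]1OC=C2C(=O)O[C@H](CO[Si](c3ccccc3)(c3ccccc3)C(C)(C)C)[C@H]2[C@H]1O | intermediate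
13 | C1 ketone | CON(C)C(=O)[C@](C)(O)[C@H]1OC=C2C(=O)O[C@H](CO[Si](c3ccccc3)(c3ccccc3)C(C)(C)C)[C@H]2C1=O | intermediate
14 | 1,3-anti diol (C1–OH trans to the C9 side chain) | CON(C)C(=O)[C@](C)(O)[C@H]1OC=C2C(=O)O[C@H](CO[Si](c3ccccc3)(c3ccccc3)C(C)(C)C)[C@H]2[C@@H]1O | intermediate
15 | methyl ketone diol | CC(=O)[C@](C)(O)[C@H]1OC=C2C(=O)O[C@H](CO[Si](c3ccccc3)(c3ccccc3)C(C)(C)C)[C@H]2[C@@H]1O | intermediate
16 | saturated diol (rings A/B cis-fused) | CC(=O)[C@](C)(O)[C@H]1OC[C@H]2C(=O)O[C@H](CO[Si](c3ccccc3)(c3ccccc3)C(C)(C)C)[C@H]2[C@@H]1O | intermediate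
17 | angelic acid | C/C=C(/C)C(=O)O | starting material
18 | angelic 2,4,6-trichlorobenzoic anhydride | C/C=C(/C)C(=O)OC(=O)c1c(Cl)cc(Cl)cc1Cl | intermediate (not isolated)
19 | C1 angelate | CC(=O)[C@](C)(O)[C@H]1OC[C@H]2C(=O)O[C@H](CO[Si](c3ccccc3)(c3ccccc3)C(C)(C)C)[C@H]2[C@@H]1OC(=O)/C(C)=C\C | intermediate
20 | C1 angelate C8 methacrylate | CC(=O)[C@](C)(OC(=O)C(C)=C)[C@H]1OC[C@H]2C(=O)O[C@H](CO[Si](c3ccccc3)(c3ccccc3)C(C)(C)C)[C@H]2[C@@H]1OC(=O)/C(C)=C\C | intermediate
21 | primary alcohol | CC(=O)[C@](C)(OC(=O)C(C)=C)[C@H]1OC[C@H]2C(=O)O[C@H](CO)[C@H]2[C@@H]1OC(=O)/C(C)=C\C | intermediate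
22 | aldehyde | CC(=O)[C@](C)(OC(=O)C(C)=C)[C@H]1OC[C@H]2C(=O)O[C@H](C=O)[C@H]2[C@@H]1OC(=O)/C(C)=C\C | intermediate
23 | diene (metathesis precursor) | CC(=O)[C@](C)(OC(=O)C(C)=C)[C@H]1OC[C@H]2C(=O)O[C@H](C=C)[C@H]2[C@@H]1OC(=O)/C(C)=C\C | intermediate
24 | CNP0342803.2 | C/C=C(/C)C(=O)O[C@H]1[C@@H]2[C@H]3/C=C(/C)C(=O)O[C@@](C)(C(C)=O)[C@H]1OC[C@H]2C(=O)O3 | target

**Step count and risks**

Total step count: 16. Longest linear sequence: 15 steps (steps 1–3 and 5–16; step 4 prepares the furan separately).

Steps most likely to fail:

Step 5 (key step). The silyl group may leave the ketene acetal before the oxidant arrives (silyl transfer to the enolate oxygen, which stops the sequence at the Michael stage), or the furan may add to the aldehyde instead of the alkene. Either lowers the share of 9 that reaches DMDO. Fallback, setting out from 6 and 8 and returning at 11: the same two bonds are still made in one operation, but under Eu(fod)3 catalysis (CH2Cl2, −40 °C), which chelates the formyl-lactone unit and drives the cycloaddition. Hydrolytic work-up gives the C8–H lactone F1. In a separate operation F1 is converted by soft enolisation (TMSOTf, Et3N, CH2Cl2, −78 °C) into silyl ketene acetal 9, which is oxidised with DMDO and desilylated as in step 5 to give 11.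

Step 16. The ruthenium alkylidene formed at the vinyl group may fail to engage the hindered, electron-poor methacrylate, so that intermolecular metathesis at the vinyl group outruns closure of the strained nine-membered ring. Fallback, setting out from 19 and returning at 24: the C4–C5 bond is made by a carbonyl addition instead. Acylation of C8–OH with 2-bromopropanoyl bromide (pyridine, CH2Cl2) gives the bromo ester F3, HF·pyridine gives the alcohol F4, and Dess–Martin oxidation gives the aldehyde F5. An intramolecular Reformatsky reaction mediated by CrCl2 (LiI, THF, high dilution), which adds to aldehydes but not to ketones, closes ring C as the β-hydroxy lactone F6. Mesylation gives the mesylate F7, and DBU-induced elimination through the ester enolate gives 24, the ring allowing only the (Z)-alkene.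

Step 7. The C1 ketone has the ring B carboxylate β to the carbonyl group and an acidic C2–H, so loss of that carboxylate by elimination, or epimerisation at C2 or C9, can compete during oxidation or work-up. Fallback, setting out from 12 and returning at 15: Mitsunobu inversion with chloroacetic acid (PPh3, DIAD, toluene, 0 °C) gives the inverted C1 chloroacetate F2 without passing through a ketone. Treatment of F2 with excess MeLi as in step 9 cleaves the chloroacetate and converts the Weinreb amide in one operation to give 15; steps 7 and 8 are bypassed.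

**Further compounds**

F1 | step 5 | lactone of rings A, B and D without the C8 hydroxyl (C8–H, either epimer) | O=C3O[C@@H]1[C@@H]2[C@@H](CO[Si](c4ccccc4)(c4ccccc4)C(C)(C)C)OC(=O)C2=CO[C@@H]1C3C
F2 | step 7 | inverted C1 chloroacetate of Weinreb amide 12 | CON(C)C(=O)[C@](C)(O)[C@H]1OC=C2C(=O)O[C@H](CO[Si](c3ccccc3)(c3ccccc3)C(C)(C)C)[C@H]2[C@@H]1OC(=O)CCl
F3 | step 16 | C8 2-bromopropanoate of 19 (epimers at the bromine-bearing carbon) | CC(=O)[C@](C)(OC(=O)C(C)Br)[C@H]1OC[C@H]2C(=O)O[C@H](CO[Si](c3ccccc3)(c3ccccc3)C(C)(C)C)[C@H]2[C@@H]1OC(=O)/C(C)=C\C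
F4 | step 16 | primary alcohol from F3 | CC(=O)[C@](C)(OC(=O)C(C)Br)[C@H]1OC[C@H]2C(=O)O[C@H](CO)[C@H]2[C@@H]1OC(=O)/C(C)=C\C
F5 | step 16 | aldehyde from F4 | CC(=O)[C@](C)(OC(=O)C(C)Br)[C@H]1OC[C@H]2C(=O)O[C@H](C=O)[C@H]2[C@@H]1OC(=O)/C(C)=C\C
F6 | step 16 | β-hydroxy nine-membered lactone (C4–OH, C5–H; epimers at C4 and C5) | C/C=C(/C)C(=O)O[C@H]1[C@@H]2[C@H]3C(O)C(C)C(=O)O[C@@](C)(C(C)=O)[C@H]1OC[C@H]2C(=O)O3
F7 | step 16 | C4 mesylate of F6 | C/C=C(/C)C(=O)O[C@H]1[C@@H]2[C@H]3C(OS(C)(=O)=O)C(C)C(=O)O[C@@](C)(C(C)=O)[C@H]1OC[C@H]2C(=O)O3
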